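# Chemoenzymatic synthesis of CNP0192310.3 by cyclase folding of geranylgeranyl diphosphate

## Numbering, conventions and remark

Skeletal carbons carry the locants C1–C17. C1 is the exocyclic methylene carbon, C2 the ring carbon that bears it, C3 the acetoxy carbon. C4–C8 follow round the eleven-membered ring (C6 bears a methyl). C9=C10 is the tetrasubstituted alkene (C10 bears a methyl). C11 and C12 are the methines shared with the cyclopentane, C13 and C14 its methylenes, C15 the quaternary carbon (methyl). C16 and C17 are the carbinol carbons, and C17 is bonded to C9. The α face is the face of the hydrindane that carries the C15 methyl, H11 and H12. CIP descriptors refer to these locants; from 8 to 15 the spatial arrangement at C6, C11, C12 and C15 is the same, although some descriptors change with the priorities.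

Remark: 5 is drawn as the free acid and is made, stored and used as its trisammonium salt; the cyclase of step 3 is assumed to be used as purified recombinant protein.

Compound key:
- 1 geranylgeraniol
- 2 alkoxysulfonium chloride (not isolated)
- 3 geranylgeranyl chloride
- 4 tris(tetrabutylammonium) hydrogen diphosphate
- 5 geranylgeranyl diphosphate
- 6 cembrene A (enzyme-bound)
- 7 bicyclic triene (enzyme-bound)
- 8 tricyclic diene
- 9 C17 enone
- 10 3-hydroxy enone
- 11 3-acetoxy enone
- 12 sodium enolate (not isolated)
- 13 3-acetoxy-16-hydroxy-17-ketone
- 14 alkoxyborohydride (not isolated)
- 15 target

## Analysis of the target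

Target 15 is a C20 tricycle: a cyclohexene (C9, C10, C11, C15, C16, C17) is cis-fused along C11–C15 to a cyclopentane (C11–C15), and an eleven-membered ring (C2–C12) is fused to the cyclopentane along C11–C12 and ends at the alkene carbon C9. Within the eleven-membered ring the tetrasubstituted C9=C10 alkene is E (C8 and C11 trans), whereas it is cis within the cyclohexene.

There are seven stereocentres, (3R,6R,11S,12R,15S,16R,17R). H11, H12 and the C15 methyl are mutually cis (α). The C16 hydroxyl is α and the C17 hydroxyl β, a trans diol that can sit diequatorially. The C3 acetate and the C6 methyl lie on the medium ring, remote from the rigid core.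

Sensitive groups are the allylic acetate next to the exocyclic methylene (substitution with allyl shift, elimination), the ionisable allylic C17 alcohol and the exocyclic alkene, which can move into the ring under acid.

The difficulty lies in the eleven-membered ring with its bridgehead-like tetrasubstituted alkene, the quaternary C15 and a C6 stereocentre with no neighbouring handle.

The strategy rests on one feature: the twenty skeletal carbons form an unbroken head-to-tail tetraprenyl chain. It runs C17, C16, C15(Me), C14, C13, C12, C2(C1), C3, C4, C5, C6(Me), C7, C8, C9, C10(Me), C11, and is cross-linked by only three bonds, C17–C9, C11–C15 and C11–C12. The chain end C11, a former methyl group, is the carbon that makes two of the three bonds.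

## Retrosynthetic reasoning

**15 to 13 (C17–H).** The C17 carbinol is taken back to the ketone of 13. The C16 hydroxyl of 13 can then bind the hydride donor and deliver hydrogen to C17 from its own face, which makes the diol trans. With this step last, the acetate is already in place and no hydroxyl ever needs protection.

**13 to 11 (C16–O).** The C16 hydroxyl is removed to give enone 11. C16 is the only α′ carbon of the ketone and C15 is quaternary, so a kinetic enolate can form in one place only and cannot eliminate. The forward reaction has to oxidise that enolate on the α face.

**11 to 10 to 9 (acetyl, then C3–O).** The acetate is cut to alcohol 10, and the C3 oxygen is then removed to give 9. Acetylation is placed here because 10 has a single hydroxyl; selective acylation of one of three secondary hydroxyls at the end could not be relied on. The C3 oxygen is introduced at the enone stage because the tetrasubstituted alkene is then part of an enone and inert to an electrophilic ene reagent, which leaves the exocyclic alkene as the only reactive one.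

**9 to 8 (C17=O).** The carbonyl is taken back to the ring methylene of hydrocarbon 8. C17 is the allylic methylene of the six-membered ring, and its oxidation provides the handle for both carbinol centres.

**8 to 5 (C17–C9, C11–C15, C11–C12).** All three cross-links are cut at once, which unfolds the tricycle to the all-E chain of 5, with macrocycle 6 and bicycle 7 as stations. No other cut removes three rings and four stereocentres (C6, C11, C12, C15) while leading to a precursor two steps from a purchasable alcohol. The forward reaction must ionise the diphosphate, close the 14-membered ring, then the cyclohexene, then the cyclopentane, and move one hydride from C11 to C6.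

**5 to 3 + 4, and 3 to 1 (C17–O–P, C17–Cl).** The diphosphate ester is cut at C17–O to allylic chloride 3 and salt 4, and 3 comes from alcohol 1 through 2. Both steps are substitutions at a primary allylic carbon that leave the 2E alkene untouched.

## Alternatives that were turned down

**Alternative 1: Ireland–Claisen ring contraction.**
- Disconnection: the C2–C12 bond, with a C13=C14 alkene and a carboxyl carbon (C1) on C2 as retron.
- Forward key step: the 14-membered lactone A1 (C1 carbonyl, ring oxygen on C14 of a preformed cyclopentene) is turned into its silyl ketene acetal (LDA, Me3SiCl). On warming it rearranges across C2=C1–O–C14–C13=C12 to acid A2, which holds the eleven-membered carbocycle.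
- For: a 14-membered lactone is easier to close than an eleven-membered carbocycle; the suprafacial shift carries the C14 configuration over to C12; every step is established chemistry.
- Against: A1 must already contain the hydrindene with C15, the protected trans diol, the tetrasubstituted alkene, C3 and C6, so the linear sequence before the key step is long. The ester enolate at C2 is β to the C3 silyloxy group and can eliminate. After the key step C1 has to be converted from carboxyl to methylene, C13=C14 hydrogenated and several protecting groups exchanged.
- Comparison: it is stronger in precedent and in the predictability of C12. The chosen route offers all twenty carbons and four stereocentres in three steps, with no protecting group anywhere.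

**Alternative 2: transannular metathesis.**
- Disconnection: the C9=C10 double bond.
- Forward key step: in the 13-membered ring A3 the C9 methylidene and the isopropenyl group on C11 undergo ring-closing metathesis with RuCl2(=CH-C6H4-2-OiPr)(1,3-di-o-tolylimidazolidin-2-ylidene). This forms the tetrasubstituted alkene and, with it, the cyclohexene and the eleven-membered ring of A4.
- For: the hardest alkene is made last from a less strained ring, and A4 already carries all three oxygens. On this point the alternative is stronger, since it needs no C–H oxidation.
- Against: a tetrasubstituted alkene from two 1,1-disubstituted olefins is at the limit of metathesis. A3 holds a third such olefin (C1=C2) that can enter competing ring closures. A3 itself, with seven stereocentres on a medium ring, needs a long synthesis, and the end game needs a silyl-to-acetyl exchange and acetal removal next to an ionisable allylic alcohol.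
- Comparison: the chosen route pays with three late oxidations, but reaches the skeleton far sooner and sets C6, C11, C12 and C15 in one step.

**Alternative 3: transannular Michael–aldol annulation.**
- Disconnection: C11–C15 and C9=C10.
- Forward key step: in the 14-membered keto-enone A5, base turns the acetonyl group on C12 into its C11 enolate, which adds to C15 of the C15=C16–C17=O enone and closes the cyclopentane. C9 of the C17 ketone then condenses with the C10 carbonyl to give the cyclohexenone of A6.
- For: two rings and the tetrasubstituted enone come from textbook reactions, and A6 already has the C17 carbonyl and the C3 oxygen. The site-selectivity question of my step 4 does not arise; here the alternative is stronger.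
- Against: C12 is the only stereocentre near the reacting atoms, so the quaternary C15 and the ring fusion depend on the conformation of the macrocycle. The methyl ketone can enolise towards either side. A5, with four functional sites on a 14-membered ring, is itself a long synthesis.
- Comparison: the chosen route replaces this uncertain conformational control by an active site and saves most of the steps. Alternative 3 is kept as the fallback for the key step.

Key step: step 3

## Route

Step 1
Reactants: 1 (2E,6E,10E)-geranylgeraniol
Product: 3 (2E,6E,10E)-geranylgeranyl chloride, via geranylgeranyloxydimethylsulfonium chloride 2 (not isolated)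
Conditions: NCS, Me2S, CH2Cl2, −30 °C to 0 °C
Reagents that add atoms: N-chlorosuccinimide, O=C1CCC(=O)N1Cl
Why: Corey–Kim chlorination: the alcohol is activated as alkoxysulfonium salt 2 and displaced by chloride in an SN2 reaction under neutral conditions, which keeps the 2E geometry and avoids allylic transposition.

Step 2
Reactants: 3 (2E,6E,10E)-geranylgeranyl chloride; 4 tris(tetrabutylammonium) hydrogen diphosphate
Product: 5 (2E,6E,10E)-geranylgeranyl diphosphate (trisammonium salt)
Conditions: MeCN, rt; then Dowex 50W-X8 (NH4+ form), aq. NH4HCO3/iPrOH; cellulose chromatography
Reagents that add atoms: none
Why: SN2 displacement of the primary allylic chloride by the diphosphate anion in dry acetonitrile, the standard diphosphorylation of prenyl halides; the non-basic nucleophile attacks C17 without allyl shift, and cation exchange gives the water-soluble salt that the enzyme needs.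

Step 3
Reactants: 5 (2E,6E,10E)-geranylgeranyl diphosphate
Product: 8 tricyclic diene (the 3,16,17-trideoxy skeleton of 15), via cembrene A 6 (not isolated), via bicyclic triene 7 (not isolated)
Conditions: engineered class 1 diterpene synthase, MgCl2, HEPES buffer pH 7.5, 30 °C, n-hexane overlay
Reagents that add atoms: none
Why: Proposed new method: no characterised enzyme or reagent is known to give 8, so the step presupposes a class 1 diterpene synthase of this product specificity, to be found by genome mining or evolved from a cembrene A synthase; the closest known reactions are the cyclisations of 5 to cembrene A and to polycyclic diterpenes by class 1 synthases, which ionise the diphosphate with a Mg2+ cluster and steer the cations by the contour of the active site. First, ionisation gives the C15–C16–C17 allyl cation, C9 of the terminal alkene attacks C17 in a 14-membered closure that is exocyclic with respect to the attacking alkene (Markovnikov, tertiary C10 cation), and loss of a methyl proton gives 6. Second, reprotonation at C16 creates the tertiary C15 cation, which the isopropenyl carbon C11 captures in a six-membered closure endocyclic with respect to the attacking alkene, and loss of H9 gives 7. Third, protonation at C5 gives the tertiary C6 cation, which takes the β hydride of C11 through space across the ring, and C12 of the C12=C2 alkene attacks the resulting C9–C10–C11 allyl cation at C11 in a five-membered closure exocyclic with respect to that alkene, which also completes the eleven-membered ring; the C2 cation then loses a C1 proton. C15 is set by the face of the C15 cation that the fold presents to C11, C6 by the face that receives the hydride, C12 by the face of the E-configured C12=C2 alkene that meets C11, and C11 by the tether C12–C13–C14, which can reach C11 only on the face of the C15–C14 bond and so enforces the cis ring fusion. The step needs control over which alkene is protonated and which proton is lost at each stage; the substrate contributes the all-E geometry, the Markovnikov preference at every closure and the short tether, and the rest must come from the active site.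

Step 4
Reactants: 8 tricyclic diene
Product: 9 C17 enone (17-oxo derivative of 8)
Conditions: CrO3, 3,5-dimethylpyrazole, CH2Cl2, −20 °C
Reagents that add atoms: chromium trioxide, O=[Cr](=O)=O
Why: Allylic oxidation of a ring methylene by the CrO3–3,5-dimethylpyrazole complex; the electron-rich tetrasubstituted alkene is attacked in preference to the 1,1-disubstituted one, as in the oxidation of terpene ring methylenes that leaves an isopropenyl group intact. C17 carries the only allylic methylene hydrogen held axial and parallel to the π system in the six-membered ring, whereas the C8 and C11 hydrogens lie near the nodal plane because the C8–C7 and C11–C12 bonds leave the alkene plane to span the eleven-membered ring; no stereocentre is formed.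

Step 5
Reactants: 9 C17 enone
Product: 10 (3R)-3-hydroxy enone
Conditions: SeO2 (cat.), tBuOOH, salicylic acid (cat.), CH2Cl2, 0 °C to rt
Reagents that add atoms: selenium dioxide, O=[Se]=O (oxygen donor, regenerated by tert-butyl hydroperoxide, CC(C)(C)OO)
Why: Selenium dioxide allylic hydroxylation (ene reaction, then [2,3]-sigmatropic shift): the enone alkene is inert to the electrophilic ene step, and on the exocyclic alkene the methylene C3 reacts before the methine C12 (usual order CH2 before CH). Oxygen ends on the face that selenium attacks; the outer α face, on which C12 carries only hydrogen, is expected to be used because the other face is turned towards C11 and the six-membered ring beneath, and this gives the 3R alcohol.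

Step 6
Reactants: 10 (3R)-3-hydroxy enone
Product: 11 (3R)-3-acetoxy enone
Conditions: Ac2O, pyridine, DMAP (cat.), CH2Cl2, 0 °C to rt
Reagents that add atoms: acetic anhydride, CC(=O)OC(C)=O
Why: Nucleophile-catalysed acylation of the only hydroxyl in the molecule; no stereocentre is touched and no selectivity between hydroxyls is required at this stage.

Step 7
Reactants: 11 (3R)-3-acetoxy enone
Product: 13 (3R,16R)-3-acetoxy-16-hydroxy-17-ketone, via sodium enolate 12 (not isolated)
Conditions: NaN(SiMe3)2, THF, −78 °C; 2-(phenylsulfonyl)-3-phenyloxaziridine, −78 °C; AcOH quench
Reagents that add atoms: 2-(phenylsulfonyl)-3-phenyloxaziridine, O=S(=O)(c1ccccc1)N1OC1c1ccccc1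
Why: Kinetic deprotonation on the α′ side gives the cross-conjugated enolate 12 (C16 is the only α′ carbon and the ketone is far more acidic than the acetate), which the N-sulfonyloxaziridine oxidises (Davis enolate hydroxylation). The oxidant is expected to approach C16 from the α face, because the β face is closed by the syn-axial C11–C12 bond and the cyclopentane; the equatorial 16α-hydroxy ketone so formed is also the more stable epimer.

Step 8
Reactants: 13 (3R,16R)-3-acetoxy-16-hydroxy-17-ketone
Product: 15 CNP0192310.3 (the 3-acetoxy-16α,17β-diol), via alkoxydiacetoxyborohydride 14 (not isolated)
Conditions: Me4NBH(OAc)3, MeCN/AcOH (1:1), −25 °C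
Reagents that add atoms: none
Why: Hydroxyl-directed reduction of the Saksena–Evans type: the C16 hydroxyl exchanges an acetate on boron to give 14, which delivers hydride intramolecularly to C17 on the face of the C16 oxygen, so the new hydroxyl is trans to it (17β, 17R). Free triacetoxyborohydride does not reduce the conjugated ketone, the acetate or the alkenes at this temperature, so only the bound hydride reacts.

## Compound list

1 | (2E,6E,10E)-geranylgeraniol | CC(C)=CCC/C(C)=C/CC/C(C)=C/CC/C(C)=C/CO | starting material
2 | geranylgeranyloxydimethylsulfonium chloride (not isolated) | CC(C)=CCC/C(C)=C/CC/C(C)=C/CC/C(C)=C/CO[S+](C)C.[Cl-] | intermediate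
3 | (2E,6E,10E)-geranylgeranyl chloride | CC(C)=CCC/C(C)=C/CC/C(C)=C/CC/C(C)=C/CCl | intermediate
4 | tris(tetrabutylammonium) hydrogen diphosphate | CCCC[N+](CCCC)(CCCC)CCCC.CCCC[N+](CCCC)(CCCC)CCCC.CCCC[N+](CCCC)(CCCC)CCCC.OP(=O)([O-])OP(=O)([O-])[O-] | starting material
5 | (2E,6E,10E)-geranylgeranyl diphosphate (drawn as the acid, used as the trisammonium salt) | CC(C)=CCC/C(C)=C/CC/C(C)=C/CC/C(C)=C/COP(=O)(O)OP(=O)(O)O | intermediate
6 | cembrene A, (R,1E,5E,9E)-1,5,9-trimethyl-12-(prop-1-en-2-yl)cyclotetradeca-1,5,9-triene (enzyme-bound, not isolated; drawn as the R epimer at C9, a centre that is erased in the next stage) | C=C(C)[C@@H]1CC/C(C)=C/CC/C(C)=C/CC/C(C)=C/C1 | intermediate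
7 | bicyclic triene (enzyme-bound, not isolated): cyclohexene closed by C11–C15 with C9=C10 tetrasubstituted, E alkenes C5=C6 and C12=C2 in the 14-membered outer ring, C15 configured as in 8 | CC1=C2CC/C(C)=C/CC/C(C)=C/CC[C@@](C)(C1)CC2 | intermediate
8 | tricyclic diene (6S,11R,12R,15R): C1=C2 exocyclic methylene, C9=C10 alkene, H11, H12 and C15 methyl all α, C6 methyl as in 15 | C=C1CCC[C@H](C)CCC2=C(C)[C@@H]3[C@H]1CC[C@]3(C)CC2 | intermediate
9 | C17 enone (6S,11R,12R,15R), 17-oxo derivative of 8 | C=C1CCC[C@H](C)CCC2=C(C)[C@@H]3[C@H]1CC[C@]3(C)CC2=O | intermediate
10 | (3R)-3-hydroxy enone (3R,6R,11R,12R,15R) | C=C1[C@H](O)CC[C@H](C)CCC2=C(C)[C@@H]3[C@H]1CC[C@]3(C)CC2=O | intermediate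
11 | (3R)-3-acetoxy enone (3R,6R,11R,12R,15R) | C=C1[C@H](OC(C)=O)CC[C@H](C)CCC2=C(C)[C@@H]3[C@H]1CC[C@]3(C)CC2=O | intermediate
12 | sodium C16=C17 enolate of 11 (not isolated) | C=C1[C@H](OC(C)=O)CC[C@H](C)CCC2=C(C)[C@@H]3[C@H]1CC[C@]3(C)C=C2[O-].[Na+] | intermediate
13 | 3-acetoxy-16α-hydroxy-17-ketone (3R,6R,11S,12R,15S,16R) | C=C1[C@H](OC(C)=O)CC[C@H](C)CCC2=C(C)[C@@H]3[C@H]1CC[C@]3(C)[C@@H](O)C2=O | intermediate
14 | tetramethylammonium C16-alkoxy(diacetoxy)borohydride of 13 (not isolated) | C=C1[C@H](OC(C)=O)CC[C@H](C)CCC2=C(C)[C@@H]3[C@H]1CC[C@]3(C)[C@@H](O[BH-](OC(C)=O)OC(C)=O)C2=O.C[N+](C)(C)C | intermediate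
15 | CNP0192310.3, (3R,6R,11S,12R,15S,16R,17R)-3-acetoxy-16α,17β-diol | C=C1[C@H](OC(C)=O)CC[C@H](C)CCC2=C(C)[C@@H]3[C@H]1CC[C@]3(C)[C@@H](O)[C@@H]2O | target

## Step count and least certain steps

Total: 8 steps. Longest linear sequence: 8 steps from 1 (4 enters in step 2).

**Step 3 (key step).** The cascade may leave the enzyme too early, as the macrocyclic or the bicyclic hydrocarbon. The wrong alkene may be protonated, or the C6 cation may be quenched by water or by proton loss before the hydride arrives. Each of the later stages needs an acid–base pair and a fold that a cembrene-forming active site does not have by default. The fallback uses known chemistry and gives up the chain-folding idea. It sets out from none of the numbered compounds, because 1, 3 and 5 all carry the C5=C6 alkene, which no reagent can saturate beside the other three. It starts from the 14-membered keto-enone A5, which has to be assembled separately by fragment coupling and macrocyclisation. Base (KOtBu, tBuOH) effects the transannular Michael addition and aldol condensation to the tricyclic enone A6. Bu4NF in THF then removes the silyl group, and the route is rejoined at 10.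

**Step 4.** Hydrogen abstraction may occur at C8, C11, the C10 methyl or next to the exocyclic alkene instead of C17, since all are allylic and only the alignment of the axial C17–H favours the desired site. Fallback from 8: dye-sensitised singlet oxygen reacts with the tetrasubstituted alkene far faster than with the 1,1-disubstituted one. It should enter on the open α face and take the axial α hydrogen of C17 in an ene reaction, giving the 10α-hydroperoxide with a C9=C17 alkene F1. PPh3 reduces it to the tertiary allylic alcohol F2, and pyridinium chlorochromate (C5H5NH[CrO3Cl]) effects the oxidative 1,3-transposition back to 9.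

**Step 5.** Facial selectivity at C3 may be poor or reversed, because it depends on the conformation of the medium ring about C12–C2–C3. Abstraction of H12 may also compete. Fallback from 9: if selenium uses the other face, the (3S)-alcohol F3 forms, alone or mixed with 10. Dess–Martin oxidation converts either epimer into the 3,17-dione F4. Its C3 carbonyl is the less hindered and more electrophilic of the two, and is reduced with catecholborane and (S)-2-methyl-CBS-oxazaborolidine. With the alkenyl group as the large substituent, reagent control gives the 3R alcohol, and hydride arrives from the face that selenium had used. The route is rejoined at 10.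

**Step 7.** The oxidant may attack the β face, since the axial C15 methyl hinders the α face as well, and some deprotonation of the acetate may occur. Fallback from 11: the hydroxylation mixture that contains the 16β-hydroxy epimer F5 is treated with DBU in toluene under argon. Equilibration through the enediolate moves the axial hydroxyl, which is syn to the C11–C12 bond, into the equatorial position, so that thermodynamic control gives 13.

**Step 8.** The bound hydride may be transferred sluggishly to the hindered conjugated carbonyl, or an external pathway may deliver hydrogen to the β face; the new allylic alcohol could also ionise in acetic acid.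

## Further compounds

F0 | step 3 | none | none
F1 | step 4 | 10α-hydroperoxide with C9=C17 alkene (ene product of 8) | C=C1CCC[C@H](C)CCC2=CC[C@@]3(C)CC[C@@H]1[C@H]3[C@]2(C)OO
F2 | step 4 | 10α-hydroxy compound with C9=C17 alkene (tertiary allylic alcohol) | C=C1CCC[C@H](C)CCC2=CC[C@@]3(C)CC[C@@H]1[C@H]3[C@]2(C)O
F3 | step 5 | (3S)-3-hydroxy enone, C3 epimer of 10 | C=C1[C@@H](O)CC[C@H](C)CCC2=C(C)[C@@H]3[C@H]1CC[C@]3(C)CC2=O
F4 | step 5 | 3,17-dione (2-methylene-3-ketone and C17 enone) | C=C1C(=O)CC[C@H](C)CCC2=C(C)[C@@H]3[C@H]1CC[C@]3(C)CC2=O
F5 | step 7 | 3-acetoxy-16β-hydroxy-17-ketone, C16 epimer of 13 | C=C1[C@H](OC(C)=O)CC[C@H](C)CCC2=C(C)[C@@H]3[C@H]1CC[C@]3(C)[C@H](O)C2=O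
A1 | alternative 1 | 14-membered lactone (C1 carbonyl, ring oxygen on C14β of the cyclopentene; C3 silyl ether, C16/C17 methoxymethyl ethers) | O=C1C[C@H](O[Si](C)(C)C(C)(C)C)CC[C@H](C)CCC2=C(C)[C@@H]3C=C[C@H](O1)[C@]3(C)[C@@H](OCOC)[C@@H]2OCOC
A2 | alternative 1 | eleven-membered carbocyclic acid with C13=C14 alkene (product of the ring contraction) | OC(=O)[C@@H]1[C@H](O[Si](C)(C)C(C)(C)C)CC[C@H](C)CCC2=C(C)[C@@H]3[C@H]1C=C[C@]3(C)[C@@H](OCOC)[C@@H]2OCOC
A3 | alternative 2 | 13-membered ring with C9 methylidene and isopropenyl group on C11 (metathesis substrate) | C=C1[C@H](O[Si](C)(C)C(C)(C)C)CC[C@H](C)CCC(=C)[C@@H](OCOC)[C@H](OCOC)[C@@]2(C)CC[C@@H]1[C@H]2C(C)=C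
A4 | alternative 2 | protected target skeleton (C3 silyl ether, C16/C17 methoxymethyl ethers) | C=C1[C@H](O[Si](C)(C)C(C)(C)C)CC[C@H](C)CCC2=C(C)[C@@H]3[C@H]1CC[C@]3(C)[C@@H](OCOC)[C@@H]2OCOC
A5 | alternative 3 | 14-membered keto-enone with acetonyl group on C12 (annulation substrate) | C=C1[C@H](O[Si](C)(C)C(C)(C)C)CC[C@H](C)CCCC(=O)/C=C(C)/CC[C@@H]1CC(C)=O
A6 | alternative 3 | tricyclic C17 enone with C3 silyl ether | C=C1[C@H](O[Si](C)(C)C(C)(C)C)CC[C@H](C)CCC2=C(C)[C@@H]3[C@H]1CC[C@]3(C)CC2=O
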